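**Retrosynthetic overview**
1. Target = (3R,3'R,6'R)-7,8-didehydro-β,ε-carotene-3,3'-diol. The last C–C bond made is the C7≡C8 triple bond itself: a β-ring C7 α-sulfonyl carbanion (a polarity-reversed allylic carbon) adds to the C8 carbonyl carbon of an all-E C30 apo-aldehyde, then double elimination. Both carbons are electrophilic in their parent forms (allylic halide, aldehyde).
2. C30 aldehyde ⇐ C27 ⇐ C25 aldehyde (C3 and C2 Wittig extensions) ⇐ ε-C15 phosphonium salt + C10 dialdehyde. All E/Z equilibration is finished before the alkyne exists, so 9E is never exposed to isomerisation.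
3. ε-C15 unit ⇐ racemic α-ionone: HWE, allylic oxidation, trans-selective reduction, lipase resolution (3'R,6'R).
4. β-Ring sulfone ⇐ ketoisophorone: enzymatic C=C reduction, hydride reduction (sets 3R), PhSO2CH2 addition, dehydration.
5. Rings: none is built; both six-membered rings are bought (ketoisophorone → β-ring, α-ionone → ε-ring).

Assumption: lipase PS is taken to acetylate the (3S)-carbinol of the racemic ε-ring alcohol, leaving the (3R,6R)-alcohol; positions are quoted in carotenoid numbering; TBS = tert-butyldimethylsilyl; all polyene work is done under argon in dim light.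

**Step 1**
Reactants: 1 ketoisophorone (2,6,6-trimethylcyclohex-2-ene-1,4-dione)
Product: 2 (6R)-levodione [(R)-2,2,6-trimethylcyclohexane-1,4-dione]
Conditions: ene-reductase OYE2, NADP+ (cat.), glucose dehydrogenase, D-glucose, phosphate buffer pH 6.5, 30 °C
Reagents that add atoms: none
Why: Ene-reductase (old yellow enzyme) asymmetric reduction of the activated C=C, the isolated-enzyme version of the classical yeast reduction, in which flavin hydride adds to the β-carbon and a proton to the methyl-bearing α-carbon, which becomes the (R) centre (≥95% ee), while glucose dehydrogenase recycles the cofactor.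

**Step 2**
Reactants: 2 (6R)-levodione
Product: 3 (4R,6R)-actinol [(4R,6R)-4-hydroxy-2,2,6-trimethylcyclohexan-1-one]
Conditions: LiBH(s-Bu)3, THF, −78 °C
Reagents that add atoms: none
Why: Bulky-hydride reduction that touches only the unhindered C4 carbonyl (C1 is flanked by three methyl groups) and attacks it equatorially, anti to the axial C2 methyl, giving the axial alcohol trans to the 6-methyl group, i.e. the (4R) centre that becomes C3 (R) of the target (1,3-diaxial control as in 3,3,5-trimethylcyclohexanone).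

**Step 3**
Reactants: 3 (4R,6R)-actinol
Product: 4 (4R,6R)-4-(TBSO)-2,2,6-trimethylcyclohexan-1-one
Conditions: TBSCl, imidazole, DMF, rt
Reagents that add atoms: tert-butyldimethylsilyl chloride (TBSCl), CC(C)(C)[Si](C)(C)Cl
Why: Standard silyl ether formation on the secondary alcohol, needed because the later carbanion and dehydration steps would attack a free hydroxyl; no stereocentre is touched.

**Step 4**
Reactants: 4 (4R,6R)-4-(TBSO)-2,2,6-trimethylcyclohexan-1-one; 5 methyl phenyl sulfone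
Product: 7 (4R,6R)-4-(TBSO)-2,2,6-trimethyl-1-[(phenylsulfonyl)methyl]cyclohexan-1-ol (both C1 epimers), via (phenylsulfonyl)methyllithium 6 (not isolated)
Conditions: 5, n-BuLi, THF, −78 °C; CeCl3 (anhydrous); then 4, −78 → 0 °C
Reagents that add atoms: none
Why: 1,2-Addition of a sulfonyl-stabilised carbanion (Julia-type carbonyl addition) in which transmetalation to cerium curbs enolisation of the hindered ketone; the new carbinol centre forms as a mixture that is erased in step 5.

**Step 5**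
Reactants: 7 (4R,6R)-4-(TBSO)-2,2,6-trimethyl-1-[(phenylsulfonyl)methyl]cyclohexan-1-ol
Product: 9 (R)-tert-butyldimethyl{[3,5,5-trimethyl-4-(phenylsulfonylmethyl)cyclohex-3-en-1-yl]oxy}silane (β-ring allyl sulfone), via exocyclic vinyl sulfone 8 (not isolated)
Conditions: SOCl2, pyridine, CH2Cl2, 0 °C; then DBU (cat.), toluene, 80 °C
Reagents that add atoms: none
Why: Dehydration of the tertiary alcohol through its chlorosulfite (E2) followed by base-catalysed vinyl-to-allyl sulfone isomerisation, which funnels all material to the thermodynamically preferred tetrasubstituted β,γ-unsaturated sulfone; the former methyl-bearing stereocentre becomes sp2 as planned and the silyloxy centre is untouched.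

**Step 6**
Reactants: 10 racemic α-ionone [(E)-4-(2,6,6-trimethylcyclohex-2-en-1-yl)but-3-en-2-one]; 11 triethyl phosphonoacetate
Product: 13 ethyl (2E,4E)-3-methyl-5-(2,6,6-trimethylcyclohex-2-en-1-yl)penta-2,4-dienoate (racemic), via phosphonate carbanion sodium salt 12 (not isolated)
Conditions: NaH, THF, 0 → 50 °C; chromatography removes the 2Z isomer
Reagents that add atoms: none
Why: Horner–Wadsworth–Emmons olefination of the methyl ketone, E-selective (about 85:15) as usual for stabilised phosphonate carbanions; the ring stereocentre is racemic at this stage by design.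

**Step 7**
Reactants: 13 ethyl (2E,4E)-3-methyl-5-(2,6,6-trimethylcyclohex-2-en-1-yl)penta-2,4-dienoate
Product: 14 ethyl (2E,4E)-3-methyl-5-(2,6,6-trimethyl-4-oxocyclohex-2-en-1-yl)penta-2,4-dienoate (racemic)
Conditions: t-BuOOH (70% aq.), Rh2(C6H10NO)4 [dirhodium tetrakis(caprolactamate), 1 mol %], CH2Cl2, 40 °C
Reagents that add atoms: tert-butyl hydroperoxide, CC(C)(C)OO
Why: Allylic C–H oxidation by the tert-butylperoxyl radical chain (Kharasch-type, dirhodium-catalysed), in which hydrogen is abstracted from the ring CH2 next to the electron-rich trisubstituted alkene rather than from the hindered doubly allylic C–H or the electron-poor dienoate, and that position is taken on to the enone.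

**Step 8**
Reactants: 14 ethyl (2E,4E)-3-methyl-5-(2,6,6-trimethyl-4-oxocyclohex-2-en-1-yl)penta-2,4-dienoate
Product: 15 ethyl (2E,4E)-5-[(1RS,4RS)-4-hydroxy-2,6,6-trimethylcyclohex-2-en-1-yl]-3-methylpenta-2,4-dienoate (racemic trans alcohol)
Conditions: LiBH(s-Bu)3 (1.05 equiv), THF, −78 °C; chromatography removes the cis isomer
Reagents that add atoms: none
Why: 1,2-Reduction of the β-substituted cyclohexenone by a bulky hydride that approaches anti to the pseudoaxial methyl of the ring gem-dimethyl group, on the face carrying the pseudoaxial side chain, so the new hydroxyl is set trans to the chain (the 3',6'-trans relationship of the target); the dienoate is inert at −78 °C.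

**Step 9**
Reactants: 15 racemic trans alcohol
Product: 16 ethyl (2E,4E)-5-[(1R,4R)-4-hydroxy-2,6,6-trimethylcyclohex-2-en-1-yl]-3-methylpenta-2,4-dienoate
Conditions: lipase PS (Burkholderia cepacia), vinyl acetate, t-BuOMe, 30 °C, to 55% conversion; chromatography
Reagents that add atoms: none
Why: Lipase-catalysed kinetic resolution by irreversible transesterification, in which the (1S,4S)-enantiomer is acetylated and the unreacted (1R,4R)-alcohol is recovered in ≥98% ee past 50% conversion, fixing both ε-ring stereocentres of the target (3'R,6'R).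

**Step 10**
Reactants: 16 (1R,4R)-hydroxy dienoate
Product: 17 ethyl (2E,4E)-5-[(1R,4R)-4-(TBSO)-2,6,6-trimethylcyclohex-2-en-1-yl]-3-methylpenta-2,4-dienoate
Conditions: TBSCl, imidazole, DMF, rt
Reagents that add atoms: tert-butyldimethylsilyl chloride (TBSCl), CC(C)(C)[Si](C)(C)Cl
Why: Silyl ether formation protects the allylic hydroxyl against the hydride, acid and strong-base steps that follow; stereocentres are untouched.

**Step 11**
Reactants: 17 silyl-protected dienoate
Product: 18 (2E,4E)-5-[(1R,4R)-4-(TBSO)-2,6,6-trimethylcyclohex-2-en-1-yl]-3-methylpenta-2,4-dien-1-ol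
Conditions: i-Bu2AlH, CH2Cl2, −78 °C
Reagents that add atoms: none
Why: Ester to primary allylic alcohol by aluminium hydride 1,2-reduction at low temperature, which leaves the diene and the silyl ether intact.

**Step 12**
Reactants: 18 C15 dienol
Product: 19 {(2E,4E)-5-[(1R,4R)-4-(TBSO)-2,6,6-trimethylcyclohex-2-en-1-yl]-3-methylpenta-2,4-dien-1-yl}triphenylphosphonium bromide
Conditions: PPh3·HBr, CH2Cl2, 0 °C → rt
Reagents that add atoms: triphenylphosphine hydrobromide, [Br-].[PH+](c1ccccc1)(c1ccccc1)c1ccccc1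
Why: Acid-promoted ionisation of the dienylic alcohol and capture of the pentadienyl cation by triphenylphosphine at the primary terminus (standard allylic phosphonium salt formation), under aprotic conditions that the silyl ether survives.

**Step 13**
Reactants: 19 ε-C15 phosphonium bromide; 20 (2E,4E,6E)-2,7-dimethylocta-2,4,6-trienedial (C10 dialdehyde)
Product: 22 (2E,4E,6E,8E,10E,12E)-2,7,11-trimethyl-13-[(1R,4R)-4-(TBSO)-2,6,6-trimethylcyclohex-2-en-1-yl]trideca-2,4,6,8,10,12-hexaenal (C25 aldehyde), via phosphorus ylide 21 (not isolated)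
Conditions: NaOMe, MeOH/CH2Cl2, 0 °C (19 added to 2 equiv of 20); then I2 (cat.), hexane/CH2Cl2, daylight, rt
Reagents that add atoms: none
Why: Wittig olefination forming C11'=C12', in which mono-olefination is favoured because the dialdehyde is used in excess and the remaining aldehyde of the product is a less electrophilic extended polyenal, and iodine-catalysed photoequilibration converts the E/Z mixture at the new double bond to the all-E aldehyde.

**Step 14**
Reactants: 22 C25 aldehyde; 23 (1,3-dioxolan-2-ylmethyl)triphenylphosphonium bromide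
Product: 26 (2E,4E,6E,8E,10E,12E,14E)-4,9,13-trimethyl-15-[(1R,4R)-4-(TBSO)-2,6,6-trimethylcyclohex-2-en-1-yl]pentadeca-2,4,6,8,10,12,14-heptaenal (C27 aldehyde), via dioxolanylmethylene ylide 24 (not isolated), via polyenyl dioxolane 25 (not isolated)
Conditions: 23, t-BuOK, THF, 0 °C → rt; then 10% aq. oxalic acid, THF, rt; I2 (cat.), daylight
Reagents that add atoms: water, O
Why: Wittig two-carbon homologation by a formylmethylene ylide masked as its dioxolane, followed by mild acetal hydrolysis and iodine-catalysed equilibration of the new C11=C12 bond to E; the silyl ether tolerates oxalic acid.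

**Step 15**
Reactants: 26 C27 aldehyde; 27 2-(triphenylphosphoranylidene)propanal
Product: 28 (2E,4E,6E,8E,10E,12E,14E,16E)-2,6,11,15-tetramethyl-17-[(1R,4R)-4-(TBSO)-2,6,6-trimethylcyclohex-2-en-1-yl]heptadeca-2,4,6,8,10,12,14,16-octaenal (C30 aldehyde)
Conditions: toluene, 80 °C, dark
Reagents that add atoms: none
Why: Wittig reaction of a stabilised ylide, which is E-selective and delivers the (E)-2-methyl-2-enal terminus, so that the 9E geometry and the C8 aldehyde are in place before the alkyne is made.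

**Step 16**
Reactants: 9 β-ring allyl sulfone; 28 C30 aldehyde
Product: 32 (3R,3'R,6'R)-3,3'-bis(tert-butyldimethylsilyloxy)-7,8-didehydro-β,ε-carotene, via lithiated sulfone 29 (not isolated), via phosphate adduct 30 (not isolated), via vinyl sulfone 31 (not isolated)
Conditions: 9, LiN(SiMe3)2 (1.2 equiv), THF, −78 °C; 28; ClP(O)(OEt)2, −78 → 0 °C; LiN(SiMe3)2 (4 equiv), −78 °C → rt, dark
Reagents that add atoms: none
Why: The phenylsulfonyl group reverses the polarity of C7 (an electrophilic carbon in the corresponding allylic halide), so carbanion 29 adds 1,2 to the aldehyde carbon C8 (Julia-type addition, the same pairing of a cyclogeranyl sulfone and a 2-methyl-2-enal used in sulfone routes to retinoids), the adduct is trapped in situ as phosphate 30, and two base-induced eliminations (E1cB loss of phosphate to vinyl sulfone 31, then loss of benzenesulfinate; Otera-type double elimination) create the C7≡C8 triple bond without touching the 9E or any other double bond, and no stereocentre is formed.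

**Step 17**
Reactants: 32 bis-silyl ether
Product: 33 (3R,3'R,6'R)-7,8-didehydro-β,ε-carotene-3,3'-diol (CNP0232536.1)
Conditions: Bu4NF, THF, 0 °C → rt, dark
Reagents that add atoms: none
Why: Fluoride-mediated cleavage of both secondary silyl ethers under non-acidic conditions that spare the acid-labile allylic ε-ring alcohol and the polyene; no stereocentre or double bond is affected.

**Compound list**
1 | ketoisophorone (2,6,6-trimethylcyclohex-2-ene-1,4-dione) | CC1=CC(=O)CC(C)(C)C1=O | starting material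
2 | (6R)-levodione, (R)-2,2,6-trimethylcyclohexane-1,4-dione | C[C@@H]1CC(=O)CC(C)(C)C1=O | intermediate
3 | (4R,6R)-actinol, (4R,6R)-4-hydroxy-2,2,6-trimethylcyclohexan-1-one | C[C@@H]1C[C@@H](O)CC(C)(C)C1=O | intermediate
4 | (4R,6R)-4-(TBSO)-2,2,6-trimethylcyclohexan-1-one | C[C@@H]1C[C@@H](O[Si](C)(C)C(C)(C)C)CC(C)(C)C1=O | intermediate
5 | methyl phenyl sulfone | CS(=O)(=O)c1ccccc1 | starting material
6 | (phenylsulfonyl)methyllithium (not isolated) | [Li]CS(=O)(=O)c1ccccc1 | intermediate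
7 | (4R,6R)-4-(TBSO)-2,2,6-trimethyl-1-[(phenylsulfonyl)methyl]cyclohexan-1-ol, both C1 epimers | C[C@@H]1C[C@@H](O[Si](C)(C)C(C)(C)C)CC(C)(C)C1(O)CS(=O)(=O)c1ccccc1 | intermediate
8 | tert-butyldimethyl{[(1R,5R)-3,3,5-trimethyl-4-(phenylsulfonylmethylidene)cyclohexyl]oxy}silane, exocyclic vinyl sulfone (not isolated) | C[C@@H]1C[C@@H](O[Si](C)(C)C(C)(C)C)CC(C)(C)C1=CS(=O)(=O)c1ccccc1 | intermediate
9 | (R)-tert-butyldimethyl{[3,5,5-trimethyl-4-(phenylsulfonylmethyl)cyclohex-3-en-1-yl]oxy}silane, β-ring allyl sulfone | O=S(=O)(CC1=C(C)C[C@@H](O[Si](C)(C)C(C)(C)C)CC1(C)C)c1ccccc1 | intermediate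
10 | racemic α-ionone, (E)-4-(2,6,6-trimethylcyclohex-2-en-1-yl)but-3-en-2-one | CC1=CCCC(C)(C)C1/C=C/C(C)=O | starting material
11 | triethyl phosphonoacetate | CCOC(=O)CP(=O)(OCC)OCC | starting material
12 | sodium salt of the triethyl phosphonoacetate carbanion (not isolated) | [Na+].CCOC(=O)[CH-]P(=O)(OCC)OCC | intermediate
13 | ethyl (2E,4E)-3-methyl-5-(2,6,6-trimethylcyclohex-2-en-1-yl)penta-2,4-dienoate, racemic | CC1=CCCC(C)(C)C1/C=C/C(C)=C/C(=O)OCC | intermediate
14 | ethyl (2E,4E)-3-methyl-5-(2,6,6-trimethyl-4-oxocyclohex-2-en-1-yl)penta-2,4-dienoate, racemic | CC1=CC(=O)CC(C)(C)C1/C=C/C(C)=C/C(=O)OCC | intermediate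
15 | ethyl (2E,4E)-5-[(1RS,4RS)-4-hydroxy-2,6,6-trimethylcyclohex-2-en-1-yl]-3-methylpenta-2,4-dienoate, racemic trans (both enantiomers written) | CC1=C[C@H](O)CC(C)(C)[C@H]1/C=C/C(C)=C/C(=O)OCC.CC1=C[C@@H](O)CC(C)(C)[C@@H]1/C=C/C(C)=C/C(=O)OCC | intermediate
16 | ethyl (2E,4E)-5-[(1R,4R)-4-hydroxy-2,6,6-trimethylcyclohex-2-en-1-yl]-3-methylpenta-2,4-dienoate | CC1=C[C@H](O)CC(C)(C)[C@H]1/C=C/C(C)=C/C(=O)OCC | intermediate
17 | ethyl (2E,4E)-5-[(1R,4R)-4-(TBSO)-2,6,6-trimethylcyclohex-2-en-1-yl]-3-methylpenta-2,4-dienoate | CC1=C[C@H](O[Si](C)(C)C(C)(C)C)CC(C)(C)[C@H]1/C=C/C(C)=C/C(=O)OCC | intermediate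
18 | (2E,4E)-5-[(1R,4R)-4-(TBSO)-2,6,6-trimethylcyclohex-2-en-1-yl]-3-methylpenta-2,4-dien-1-ol | CC1=C[C@H](O[Si](C)(C)C(C)(C)C)CC(C)(C)[C@H]1/C=C/C(C)=C/CO | intermediate
19 | {(2E,4E)-5-[(1R,4R)-4-(TBSO)-2,6,6-trimethylcyclohex-2-en-1-yl]-3-methylpenta-2,4-dien-1-yl}triphenylphosphonium bromide | CC1=C[C@H](O[Si](C)(C)C(C)(C)C)CC(C)(C)[C@H]1/C=C/C(C)=C/C[P+](c1ccccc1)(c1ccccc1)c1ccccc1.[Br-] | intermediate
20 | (2E,4E,6E)-2,7-dimethylocta-2,4,6-trienedial | O=C/C(C)=C/C=C/C=C(C)/C=O | starting material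
21 | phosphorus ylide of 19 (not isolated) | CC1=C[C@H](O[Si](C)(C)C(C)(C)C)CC(C)(C)[C@H]1/C=C/C(C)=C/C=P(c1ccccc1)(c1ccccc1)c1ccccc1 | intermediate
22 | (2E,4E,6E,8E,10E,12E)-2,7,11-trimethyl-13-[(1R,4R)-4-(TBSO)-2,6,6-trimethylcyclohex-2-en-1-yl]trideca-2,4,6,8,10,12-hexaenal | CC1=C[C@H](O[Si](C)(C)C(C)(C)C)CC(C)(C)[C@H]1/C=C/C(C)=C/C=C/C(C)=C/C=C/C=C(C)/C=O | intermediate
23 | (1,3-dioxolan-2-ylmethyl)triphenylphosphonium bromide | [Br-].C(C1OCCO1)[P+](c1ccccc1)(c1ccccc1)c1ccccc1 | starting material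
24 | (1,3-dioxolan-2-ylmethylene)triphenylphosphorane (not isolated) | C(C1OCCO1)=P(c1ccccc1)(c1ccccc1)c1ccccc1 | intermediate
25 | ethylene acetal of 26, E/Z mixture at the newly formed double bond (not isolated) | CC1=C[C@H](O[Si](C)(C)C(C)(C)C)CC(C)(C)[C@H]1/C=C/C(C)=C/C=C/C(C)=C/C=C/C=C(C)/C=CC1OCCO1 | intermediate
26 | (2E,4E,6E,8E,10E,12E,14E)-4,9,13-trimethyl-15-[(1R,4R)-4-(TBSO)-2,6,6-trimethylcyclohex-2-en-1-yl]pentadeca-2,4,6,8,10,12,14-heptaenal | CC1=C[C@H](O[Si](C)(C)C(C)(C)C)CC(C)(C)[C@H]1/C=C/C(C)=C/C=C/C(C)=C/C=C/C=C(C)/C=C/C=O | intermediate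
27 | 2-(triphenylphosphoranylidene)propanal | CC(C=O)=P(c1ccccc1)(c1ccccc1)c1ccccc1 | starting material
28 | (2E,4E,6E,8E,10E,12E,14E,16E)-2,6,11,15-tetramethyl-17-[(1R,4R)-4-(TBSO)-2,6,6-trimethylcyclohex-2-en-1-yl]heptadeca-2,4,6,8,10,12,14,16-octaenal | CC1=C[C@H](O[Si](C)(C)C(C)(C)C)CC(C)(C)[C@H]1/C=C/C(C)=C/C=C/C(C)=C/C=C/C=C(C)/C=C/C=C(\C)C=O | intermediate
29 | α-lithio derivative of sulfone 9 (not isolated) | [Li]C(C1=C(C)C[C@@H](O[Si](C)(C)C(C)(C)C)CC1(C)C)S(=O)(=O)c1ccccc1 | intermediate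
30 | C7-phenylsulfonyl C8-diethylphosphoryloxy adduct of 9 and 28, mixture at C7 and C8 (not isolated) | CC1=C[C@H](O[Si](C)(C)C(C)(C)C)CC(C)(C)[C@H]1/C=C/C(C)=C/C=C/C(C)=C/C=C/C=C(C)/C=C/C=C(\C)C(OP(=O)(OCC)OCC)C(C1=C(C)C[C@@H](O[Si](C)(C)C(C)(C)C)CC1(C)C)S(=O)(=O)c1ccccc1 | intermediate
31 | 7-(phenylsulfonyl) C7=C8 vinyl sulfone, either geometry (not isolated) | CC1=C[C@H](O[Si](C)(C)C(C)(C)C)CC(C)(C)[C@H]1/C=C/C(C)=C/C=C/C(C)=C/C=C/C=C(C)/C=C/C=C(\C)C=C(C1=C(C)C[C@@H](O[Si](C)(C)C(C)(C)C)CC1(C)C)S(=O)(=O)c1ccccc1 | intermediate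
32 | (3R,3'R,6'R)-3,3'-bis(tert-butyldimethylsilyloxy)-7,8-didehydro-β,ε-carotene | CC1=C[C@H](O[Si](C)(C)C(C)(C)C)CC(C)(C)[C@H]1/C=C/C(C)=C/C=C/C(C)=C/C=C/C=C(C)/C=C/C=C(\C)C#CC1=C(C)C[C@@H](O[Si](C)(C)C(C)(C)C)CC1(C)C | intermediate
33 | (3R,3'R,6'R)-7,8-didehydro-β,ε-carotene-3,3'-diol (CNP0232536.1) | CC1=C[C@H](O)CC(C)(C)[C@H]1/C=C/C(C)=C/C=C/C(C)=C/C=C/C=C(C)/C=C/C=C(\C)C#CC1=C(C)C[C@@H](O)CC1(C)C | target

**Totals**
Total step count: 17. Longest linear sequence: 12 steps (steps 6–15, then 16 and 17); the β-ring branch is 5 steps (1–5).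

**Three steps most likely to fail, with fallbacks**

Step 16 (late-stage addition and double elimination on the C30 polyenal). The risks are retro-addition of the hindered adduct and incomplete loss of sulfinate from vinyl sulfone 31. The fallback moves the ring–chain union one bond over, to C6–C7, and makes it by cross-coupling. It sets out from 28 and from 4. Aldehyde 28 is homologated with Me3SiC(Li)N2 (THF, −78 → 0 °C, Colvin alkyne synthesis) to (3E,5E,7E,9E,11E,13E,15E,17E)-3,7,12,16-tetramethyl-18-[(1R,4R)-4-(TBSO)-2,6,6-trimethylcyclohex-2-en-1-yl]octadeca-3,5,7,9,11,13,15,17-octaen-1-yne F1, in which the old aldehyde carbon is C8 and the new carbon is C7. Ketone 4 is converted with LiN(i-Pr)2 and PhNTf2 (THF, −78 °C) into (R)-4-(TBSO)-2,6,6-trimethylcyclohex-1-en-1-yl trifluoromethanesulfonate F2. Sonogashira coupling of the two (Pd(PPh3)4, CuI, i-Pr2NH, THF, rt) gives 32, where the route is rejoined before step 17.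

Step 4 (carbanion addition to a hindered, enolisable ketone). If (phenylsulfonyl)methyllithium only enolises 4, carbon C7 is brought in as a sulfur ylide and the sulfur as a thiolate. From 4, trimethylsulfonium iodide and n-BuLi (THF, 0 °C, Corey–Chaykovsky) give (6R,8R)-6-(TBSO)-4,4,8-trimethyl-1-oxaspiro[2.5]octane F3. PhSNa (DMF, 80 °C) opens the epoxide at CH2 to (4R,6R)-4-(TBSO)-2,2,6-trimethyl-1-[(phenylsulfanyl)methyl]cyclohexan-1-ol F4. Oxidation with H2O2 and (NH4)6Mo7O24 (cat.) in EtOH gives 7, where the route is rejoined before step 5.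

Step 7 (site selectivity of the allylic oxidation on the dienoate). If oxidation of 13 is unselective, the ring oxygen is installed before the side chain is extended, with the ketone masked. From 10, ethylene glycol, HC(OEt)3 and TsOH (cat.) give racemic 2-methyl-2-[(E)-2-(2,6,6-trimethylcyclohex-2-en-1-yl)ethenyl]-1,3-dioxolane F5. The same t-BuOOH oxidation gives racemic 4-[(E)-2-(2-methyl-1,3-dioxolan-2-yl)ethenyl]-3,5,5-trimethylcyclohex-2-en-1-one F6. LiBH(s-Bu)3 (THF, −78 °C) gives the racemic trans-3-hydroxy ketal F7. PPTS in acetone/water frees racemic trans-3-hydroxy-α-ionone F8. HWE reaction of F8 with 11 (NaH, 2.2 equiv, THF) returns to 15, where the route is rejoined before step 9.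

**Further compounds**
F1 | step 16 | (3E,5E,7E,9E,11E,13E,15E,17E)-3,7,12,16-tetramethyl-18-[(1R,4R)-4-(TBSO)-2,6,6-trimethylcyclohex-2-en-1-yl]octadeca-3,5,7,9,11,13,15,17-octaen-1-yne | CC1=C[C@H](O[Si](C)(C)C(C)(C)C)CC(C)(C)[C@H]1/C=C/C(C)=C/C=C/C(C)=C/C=C/C=C(C)/C=C/C=C(\C)C#C
F2 | step 16 | (R)-4-(TBSO)-2,6,6-trimethylcyclohex-1-en-1-yl trifluoromethanesulfonate | FC(F)(F)S(=O)(=O)OC1=C(C)C[C@@H](O[Si](C)(C)C(C)(C)C)CC1(C)C
F3 | step 4 | (6R,8R)-6-(TBSO)-4,4,8-trimethyl-1-oxaspiro[2.5]octane, spiro centre as formed | C[C@@H]1C[C@@H](O[Si](C)(C)C(C)(C)C)CC(C)(C)C12CO2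
F4 | step 4 | (4R,6R)-4-(TBSO)-2,2,6-trimethyl-1-[(phenylsulfanyl)methyl]cyclohexan-1-ol | C[C@@H]1C[C@@H](O[Si](C)(C)C(C)(C)C)CC(C)(C)C1(O)CSc1ccccc1
F5 | step 7 | racemic 2-methyl-2-[(E)-2-(2,6,6-trimethylcyclohex-2-en-1-yl)ethenyl]-1,3-dioxolane | CC1=CCCC(C)(C)C1/C=C/C1(C)OCCO1
F6 | step 7 | racemic 4-[(E)-2-(2-methyl-1,3-dioxolan-2-yl)ethenyl]-3,5,5-trimethylcyclohex-2-en-1-one | CC1=CC(=O)CC(C)(C)C1/C=C/C1(C)OCCO1
F7 | step 7 | racemic (1RS,4RS)-4-[(E)-2-(2-methyl-1,3-dioxolan-2-yl)ethenyl]-3,5,5-trimethylcyclohex-2-en-1-ol, trans (both enantiomers written) | CC1=C[C@H](O)CC(C)(C)[C@H]1/C=C/C1(C)OCCO1.CC1=C[C@@H](O)CC(C)(C)[C@@H]1/C=C/C1(C)OCCO1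
F8 | step 7 | racemic trans-3-hydroxy-α-ionone, (E)-4-[(1RS,4RS)-4-hydroxy-2,6,6-trimethylcyclohex-2-en-1-yl]but-3-en-2-one (both enantiomers written) | CC1=C[C@H](O)CC(C)(C)[C@H]1/C=C/C(C)=O.CC1=C[C@@H](O)CC(C)(C)[C@@H]1/C=C/C(C)=O
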